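**Strategy.** The plan hinges on taking the butenolide apart at its carbonyl carbon. C2 is flanked by the ring oxygen O1 and by C3, which bears the ring A dienyl arm, so deleting C2 as carbon monoxide exposes a (Z)-β-iodoenone whose ketone oxygen is the future O1. One palladium-catalysed carbonylation then forges C3–C2 and C2–O1, closes the butenolide and sets the (Z)-C5=CH bond. The precursor is an acyclic (1E,3Z,7E)-3-iodotrienone carrying the fully configured ring A triol (3-OH silylated, both tertiary hydroxyls free) and an (E)-silyloxy five-carbon stub. Ring B is attached afterwards as a tetrazolyl sulfone by Julia–Kocienski olefination.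

Key step: step 16

Assumption: (4R,6R)-actinol 1 and phosphonate 10 are taken as catalogue compounds; ring A atoms carry carotenoid numbers (C1 gem-dimethyl, C3 secondary carbinol, C5 methyl carbinol, C6 chain-bearing carbinol) and the butenolide is numbered O1, C2(=O), C3, C4, C5.

Abbreviations: TBS = tert-butyldimethylsilyl; TBDPS = tert-butyldiphenylsilyl; PT = 1-phenyl-1H-tetrazol-5-yl.

**Ring A and the iodoenone**

Step 1
Reactants: 1 (4R,6R)-4-hydroxy-2,2,6-trimethylcyclohexan-1-one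
Product: 2 (4R,6R)-4-(TBSO)-2,2,6-trimethylcyclohexan-1-one
Conditions: TBSCl, imidazole, DMF, rt
Reagents that add atoms: tert-butyldimethylsilyl chloride, SMILES CC(C)(C)[Si](C)(C)Cl
Why: Imidazole-promoted O-silylation of the only hydroxyl should give the silyl ether without touching either stereocentre.

Step 2
Reactants: 2 (4R,6R)-4-(TBSO)-2,2,6-trimethylcyclohexan-1-one
Product: 3 (4R)-4-(TBSO)-2,6,6-trimethylcyclohex-1-en-1-yl trifluoromethanesulfonate
Conditions: LiN(iPr)2, THF, −78 °C; PhNTf2, −78 °C → rt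
Reagents that add atoms: N-phenylbis(trifluoromethanesulfonimide), SMILES O=S(=O)(N(c1ccccc1)S(=O)(=O)C(F)(F)F)C(F)(F)F
Why: The ketone has an α-hydrogen on one side only (the other α-carbon is quaternary), so a single enolate forms and its O-triflation should give the tetrasubstituted enol triflate, the silyloxy stereocentre being remote and unaffected.

Step 3
Reactants: 3 (4R)-4-(TBSO)-2,6,6-trimethylcyclohex-1-en-1-yl trifluoromethanesulfonate; 4 carbon monoxide
Product: 5 methyl (4R)-4-(TBSO)-2,6,6-trimethylcyclohex-1-ene-1-carboxylate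
Conditions: Pd(OAc)2 (cat.), PPh3, Et3N, CO (1 atm), MeOH–DMF, 60 °C
Reagents that add atoms: methanol, SMILES CO
Why: Palladium-catalysed alkoxycarbonylation of an enol triflate (oxidative addition, CO insertion, methanolysis of the acylpalladium) should deliver the enoate.

Step 4
Reactants: 5 methyl (4R)-4-(TBSO)-2,6,6-trimethylcyclohex-1-ene-1-carboxylate
Product: 6 [(4R)-4-(TBSO)-2,6,6-trimethylcyclohex-1-en-1-yl]methanol
Conditions: iBu2AlH, CH2Cl2, −78 → 0 °C; aq. potassium sodium tartrate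
Reagents that add atoms: none
Why: 1,2-Reduction of the hindered conjugated ester by iBu2AlH should stop cleanly at the allylic alcohol.

Step 5
Reactants: 6 [(4R)-4-(TBSO)-2,6,6-trimethylcyclohex-1-en-1-yl]methanol
Product: 7 [(1S,4S,6S)-4-(TBSO)-2,2,6-trimethyl-7-oxabicyclo[4.1.0]heptan-1-yl]methanol (epoxide oxygen cis to the silyloxy group)
Conditions: Ti(OiPr)4, L-(+)-diethyl tartrate, t-BuOOH, 4 Å MS, CH2Cl2, −20 °C
Reagents that add atoms: tert-butyl hydroperoxide, SMILES CC(C)(C)OO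
Why: Katsuki–Sharpless asymmetric epoxidation under reagent control: the L-(+)-tartrate complex should deliver oxygen to the face of the C5=C6 bond cis to the remote C3 silyloxy group, which sets C5 and C6 together.

Step 6
Reactants: 7 [(1S,4S,6S)-4-(TBSO)-2,2,6-trimethyl-7-oxabicyclo[4.1.0]heptan-1-yl]methanol
Product: 8 (1S,2R,4S)-4-(TBSO)-1-(hydroxymethyl)-2,6,6-trimethylcyclohexane-1,2-diol
Conditions: HClO4 (cat.), THF–H2O, 0 °C
Reagents that add atoms: water, SMILES O
Why: Acid-catalysed epoxide hydrolysis should occur at C5 with inversion, because C5 is the better cation-stabilising and less hindered carbon (C6 is neopentyl and carries CH2OH) and trans-diaxial (Fürst–Plattner) attack there leads directly to the chair with the silyloxy group equatorial; this gives the trans-5,6-diol with 5-OH anti and 6-OH syn to the C3 oxygen, and the brief cold dilute acid is chosen to spare the silyl ether.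

Step 7
Reactants: 8 (1S,2R,4S)-4-(TBSO)-1-(hydroxymethyl)-2,6,6-trimethylcyclohexane-1,2-diol
Product: 9 (1R,2R,4S)-4-(TBSO)-1,2-dihydroxy-2,6,6-trimethylcyclohexane-1-carbaldehyde
Conditions: SO3·pyridine, DMSO, Et3N, CH2Cl2, 0 °C
Reagents that add atoms: none
Why: Parikh–Doering oxidation can only act on the primary alcohol (the other free hydroxyls are tertiary) and avoids glycol cleavage, and the aldehyde has no α-hydrogen to epimerise.

Step 8
Reactants: 9 (1R,2R,4S)-4-(TBSO)-1,2-dihydroxy-2,6,6-trimethylcyclohexane-1-carbaldehyde; 10 diethyl [3-(trimethylsilyl)prop-2-yn-1-yl]phosphonate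
Product: 12 (1R,2R,4S)-1-[(E)-but-1-en-3-yn-1-yl]-4-(TBSO)-2,6,6-trimethylcyclohexane-1,2-diol, via C-silylated enyne 11 (not isolated)
Conditions: LiN(SiMe3)2, THF, −78 → 0 °C; then MeOH, K2CO3, rt
Reagents that add atoms: none
Why: Horner–Wadsworth–Emmons olefination with the stabilised propargyl phosphonate anion should give the (E)-enyne (reversible addition, bulky quaternary neighbour), the weakly basic anion leaving the tertiary hydroxyls alone, and methanolysis then cleaves the alkynyl C–Si bond in the same flask.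

**Weinreb amide for the stub**

Step 9
Reactants: 13 (but-3-yn-1-yloxy)(tert-butyl)dimethylsilane
Product: 14 (E)-5-(TBSO)-3-methylpent-2-en-1-ol
Conditions: Me3Al, Cp2ZrCl2 (cat.), CH2Cl2, 0 °C → rt; then n-BuLi, (CH2O)n, THF, −30 °C → rt
Reagents that add atoms: trimethylaluminium, SMILES C[Al](C)C; paraformaldehyde (as formaldehyde), SMILES C=O
Why: Negishi zirconium-catalysed carboalumination adds methyl and aluminium syn across the terminal alkyne (methyl to the internal carbon), and the derived alanate is hydroxymethylated with retention, fixing the (E)-trisubstituted alkene.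

Step 10
Reactants: 14 (E)-5-(TBSO)-3-methylpent-2-en-1-ol
Product: 15 (E)-5-(TBSO)-1-(TBDPSO)-3-methylpent-2-ene
Conditions: TBDPSCl, imidazole, DMF, rt
Reagents that add atoms: tert-butyldiphenylsilyl chloride, SMILES CC(C)(C)[Si](Cl)(c1ccccc1)c1ccccc1
Why: Standard silylation places the more acid-stable silyl group on the allylic oxygen that will become the stub terminus.

Step 11
Reactants: 15 (E)-5-(TBSO)-1-(TBDPSO)-3-methylpent-2-ene
Product: 16 (E)-5-(TBDPSO)-3-methylpent-3-en-1-ol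
Conditions: camphorsulfonic acid (cat.), MeOH–CH2Cl2, 0 °C
Reagents that add atoms: none
Why: Acid-catalysed methanolysis should cleave the primary TBS ether much faster than the primary TBDPS ether.

Step 12
Reactants: 16 (E)-5-(TBDPSO)-3-methylpent-3-en-1-ol
Product: 17 (E)-5-(TBDPSO)-3-methylpent-3-enoic acid
Conditions: TEMPO (cat.), PhI(OAc)2, MeCN–H2O, rt
Reagents that add atoms: water, SMILES O
Why: Oxoammonium oxidation in wet acetonitrile takes the primary alcohol through the aldehyde hydrate to the acid under near-neutral conditions that should leave the β,γ-alkene in place and E.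

Step 13
Reactants: 17 (E)-5-(TBDPSO)-3-methylpent-3-enoic acid
Product: 18 (E)-5-(TBDPSO)-N-methoxy-N,3-dimethylpent-3-enamide
Conditions: MeNH(OMe)·HCl, EDCI·HCl, N-methylmorpholine, CH2Cl2, 0 °C → rt
Reagents that add atoms: N,O-dimethylhydroxylamine hydrochloride, SMILES CNOC.Cl
Why: Carbodiimide amidation with a weak amine base should form the Weinreb amide without moving the double bond into conjugation.

**Fragment union, key step and dienal**

Step 14
Reactants: 12 (1R,2R,4S)-1-[(E)-but-1-en-3-yn-1-yl]-4-(TBSO)-2,6,6-trimethylcyclohexane-1,2-diol; 18 (E)-5-(TBDPSO)-N-methoxy-N,3-dimethylpent-3-enamide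
Product: 19 (1E,7E)-9-(TBDPSO)-1-[(1R,2R,4S)-4-(TBSO)-1,2-dihydroxy-2,6,6-trimethylcyclohexyl]-7-methylnona-1,7-dien-3-yn-5-one
Conditions: n-BuLi (3 equiv), THF, −78 °C; then 18, −78 → −20 °C; cold aq. NH4Cl
Reagents that add atoms: none
Why: The lithium acetylide (both tertiary hydroxyls carried as lithium alkoxides) adds to the Weinreb amide to give a chelated tetrahedral intermediate that releases the ynone only on quench, which prevents over-addition and keeps the acidic methylene masked until work-up.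

Step 15
Reactants: 19 (1E,7E)-9-(TBDPSO)-1-[(1R,2R,4S)-4-(TBSO)-1,2-dihydroxy-2,6,6-trimethylcyclohexyl]-7-methylnona-1,7-dien-3-yn-5-one
Product: 20 (1E,3Z,7E)-9-(TBDPSO)-3-iodo-1-[(1R,2R,4S)-4-(TBSO)-1,2-dihydroxy-2,6,6-trimethylcyclohexyl]-7-methylnona-1,3,7-trien-5-one
Conditions: NaI, AcOH, rt, dark
Reagents that add atoms: sodium iodide, SMILES [Na+].[I-]
Why: Conjugate hydroiodination: iodide adds to the ynone β-carbon and the allenolate is protonated anti by acetic acid, so the kinetic (Z)-β-iodoenone with iodine cis to the carbonyl should result, both silyl ethers tolerating acetic acid at room temperature.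

Step 16
Reactants: 20 (1E,3Z,7E)-9-(TBDPSO)-3-iodo-1-[(1R,2R,4S)-4-(TBSO)-1,2-dihydroxy-2,6,6-trimethylcyclohexyl]-7-methylnona-1,3,7-trien-5-one; 4 carbon monoxide
Product: 21 (5Z)-5-[(2E)-4-(TBDPSO)-2-methylbut-2-en-1-ylidene]-3-{(E)-2-[(1R,2R,4S)-4-(TBSO)-1,2-dihydroxy-2,6,6-trimethylcyclohexyl]ethenyl}furan-2(5H)-one
Conditions: PdCl2(PPh3)2 (cat.), Et3N, CO (1 atm), THF, 50 °C
Reagents that add atoms: none
Why: Zerovalent palladium, generated from PdCl2(PPh3)2 by Et3N and CO, inserts into the C3–I bond with retention, CO insertion gives the acylpalladium on C3, and the ketone oxygen held cis to it attacks the acyl carbon while Et3N removes a proton from the doubly activated CH2 (the only enolisable position), so that C3–C2 and C2–O1 form and zerovalent palladium is released. The closest known reaction type is the palladium-catalysed carbonylative lactonisation of (Z)-β-iodoenones to (Z)-γ-ylidenebutenolides by O-enolate trapping of the acylpalladium. The one ring formed, the butenolide, closes in a 5-exo-trig acyl substitution. No stereocentre is created; the new exocyclic C5=CH bond should come out Z because the methylbutenyl chain then lies beside O1 and away from C4–H, and the E geometry of the stub alkene and of C7=C8 is carried over unchanged. The step needs O- over C-acylation of the enol (C-attack would give a cyclopentenedione) and no competing acyl capture: the cis iodide–carbonyl arrangement pre-organises O-attack, the only unhindered hydroxyl (C3–OH) is silylated, and the two tertiary hydroxyls cannot reach the acyl carbon across the (E)-C7=C8 bond.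

Step 17
Reactants: 21 (5Z)-5-[(2E)-4-(TBDPSO)-2-methylbut-2-en-1-ylidene]-3-{(E)-2-[(1R,2R,4S)-4-(TBSO)-1,2-dihydroxy-2,6,6-trimethylcyclohexyl]ethenyl}furan-2(5H)-one
Product: 22 (5Z)-5-[(2E)-4-hydroxy-2-methylbut-2-en-1-ylidene]-3-{(E)-2-[(1R,2R,4S)-1,2,4-trihydroxy-2,6,6-trimethylcyclohexyl]ethenyl}furan-2(5H)-one
Conditions: Bu4NF, AcOH, THF, 0 °C → rt
Reagents that add atoms: none
Why: Fluoride cleaves both silyl ethers in one operation, and buffering with acetic acid should protect the base-sensitive ylidenebutenolide.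

Step 18
Reactants: 22 (5Z)-5-[(2E)-4-hydroxy-2-methylbut-2-en-1-ylidene]-3-{(E)-2-[(1R,2R,4S)-1,2,4-trihydroxy-2,6,6-trimethylcyclohexyl]ethenyl}furan-2(5H)-one
Product: 23 (2E)-3-methyl-4-[(2Z)-5-oxo-4-{(E)-2-[(1R,2R,4S)-1,2,4-trihydroxy-2,6,6-trimethylcyclohexyl]ethenyl}furan-2(5H)-ylidene]but-2-enal
Conditions: MnO2, EtOAc, rt
Reagents that add atoms: none
Why: MnO2 oxidises only the primary allylic alcohol; the secondary ring hydroxyl is not allylic and the other two are tertiary.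

**Ring B sulfone**

Step 19
Reactants: 3 (4R)-4-(TBSO)-2,6,6-trimethylcyclohex-1-en-1-yl trifluoromethanesulfonate; 24 (E)-3-methylpent-2-en-4-yn-1-ol
Product: 25 (E)-5-[(4R)-4-(TBSO)-2,6,6-trimethylcyclohex-1-en-1-yl]-3-methylpent-2-en-4-yn-1-ol
Conditions: Pd(PPh3)4 (cat.), CuI (cat.), iPr2NH, DMF, 50 °C
Reagents that add atoms: none
Why: Sonogashira coupling of the enol triflate with the terminal enyne should join the fragments with the E alkene and the free hydroxyl untouched.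

Step 20
Reactants: 25 (E)-5-[(4R)-4-(TBSO)-2,6,6-trimethylcyclohex-1-en-1-yl]-3-methylpent-2-en-4-yn-1-ol; 26 (ethoxycarbonylmethylene)triphenylphosphorane
Product: 28 ethyl (2E,4E)-7-[(4R)-4-(TBSO)-2,6,6-trimethylcyclohex-1-en-1-yl]-5-methylhepta-2,4-dien-6-ynoate, via enynal 27 (not isolated)
Conditions: MnO2, Ph3P=CHCO2Et, CH2Cl2, rt
Reagents that add atoms: none
Why: Tandem allylic oxidation–Wittig reaction: the enal formed by MnO2 is trapped at once by the stabilised ylide, which should give the (2E)-enoate.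

Step 21
Reactants: 28 ethyl (2E,4E)-7-[(4R)-4-(TBSO)-2,6,6-trimethylcyclohex-1-en-1-yl]-5-methylhepta-2,4-dien-6-ynoate
Product: 29 (2E,4E)-7-[(4R)-4-(TBSO)-2,6,6-trimethylcyclohex-1-en-1-yl]-5-methylhepta-2,4-dien-6-yn-1-ol
Conditions: iBu2AlH, CH2Cl2, −78 °C; aq. potassium sodium tartrate
Reagents that add atoms: none
Why: 1,2-Reduction of the dienoate by iBu2AlH should give the dienylic alcohol without touching alkyne or silyl ether.

Step 22
Reactants: 29 (2E,4E)-7-[(4R)-4-(TBSO)-2,6,6-trimethylcyclohex-1-en-1-yl]-5-methylhepta-2,4-dien-6-yn-1-ol; 30 1-phenyl-1H-tetrazole-5-thiol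
Product: 31 5-{[(2E,4E)-7-[(4R)-4-(TBSO)-2,6,6-trimethylcyclohex-1-en-1-yl]-5-methylhepta-2,4-dien-6-yn-1-yl]sulfanyl}-1-phenyl-1H-tetrazole
Conditions: PPh3, diisopropyl azodicarboxylate, THF, 0 °C
Reagents that add atoms: none
Why: Mitsunobu thioetherification of the primary alcohol with the acidic thiol should proceed by direct displacement at the primary carbon.

Step 23
Reactants: 31 5-{[(2E,4E)-7-[(4R)-4-(TBSO)-2,6,6-trimethylcyclohex-1-en-1-yl]-5-methylhepta-2,4-dien-6-yn-1-yl]sulfanyl}-1-phenyl-1H-tetrazole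
Product: 32 5-{[(2E,4E)-7-[(4R)-4-(TBSO)-2,6,6-trimethylcyclohex-1-en-1-yl]-5-methylhepta-2,4-dien-6-yn-1-yl]sulfonyl}-1-phenyl-1H-tetrazole
Conditions: (NH4)6Mo7O24·4H2O (cat.), 30% H2O2, EtOH, 0 °C → rt
Reagents that add atoms: hydrogen peroxide, SMILES OO
Why: Molybdate-catalysed peroxide oxidation is selective for sulfur and should take the sulfide to the sulfone without epoxidising the dienyne or the ring alkene.

Step 24
Reactants: 32 5-{[(2E,4E)-7-[(4R)-4-(TBSO)-2,6,6-trimethylcyclohex-1-en-1-yl]-5-methylhepta-2,4-dien-6-yn-1-yl]sulfonyl}-1-phenyl-1H-tetrazole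
Product: 33 (1R)-3,5,5-trimethyl-4-[(3E,5E)-3-methyl-7-(PT-sulfonyl)hepta-3,5-dien-1-yn-1-yl]cyclohex-3-en-1-ol
Conditions: HF·pyridine, THF–pyridine, 0 °C → rt
Reagents that add atoms: none
Why: Non-basic fluoride removes the silyl ether without deprotonating the acidic allylic sulfone, so the final olefination needs no later deprotection.

**Final coupling**

Step 25
Reactants: 23 (2E)-3-methyl-4-[(2Z)-5-oxo-4-{(E)-2-[(1R,2R,4S)-1,2,4-trihydroxy-2,6,6-trimethylcyclohexyl]ethenyl}furan-2(5H)-ylidene]but-2-enal; 33 (1R)-3,5,5-trimethyl-4-[(3E,5E)-3-methyl-7-(PT-sulfonyl)hepta-3,5-dien-1-yn-1-yl]cyclohex-3-en-1-ol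
Product: 34 (5Z)-5-[(2E,4E,6E,8E)-11-[(4R)-4-hydroxy-2,6,6-trimethylcyclohex-1-en-1-yl]-2,9-dimethylundeca-2,4,6,8-tetraen-10-yn-1-ylidene]-3-{(E)-2-[(1R,2R,4S)-1,2,4-trihydroxy-2,6,6-trimethylcyclohexyl]ethenyl}furan-2(5H)-one (CNP0163979.1)
Conditions: NaN(SiMe3)2, THF, −78 °C → rt; then C6H6, rt, dark
Reagents that add atoms: none
Why: Julia–Kocienski olefination: the sulfonyl carbanion adds to the dienal, Smiles rearrangement and loss of SO2 and tetrazolone form the new CH=CH bond, the free hydroxyls are tolerated because the stabilised carbanion is too weak a base to be quenched by them, and any Z isomer at the new disubstituted bond is expected to relax to the all-E polyene on standing.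

**Compound list**

1 | (4R,6R)-4-hydroxy-2,2,6-trimethylcyclohexan-1-one ((4R,6R)-actinol) | C[C@H]1C(=O)C(C)(C)C[C@H](O)C1 | starting material
2 | (4R,6R)-4-(TBSO)-2,2,6-trimethylcyclohexan-1-one | C[C@H]1C(=O)C(C)(C)C[C@H](O[Si](C)(C)C(C)(C)C)C1 | intermediate
3 | (4R)-4-(TBSO)-2,6,6-trimethylcyclohex-1-en-1-yl trifluoromethanesulfonate | CC1=C(OS(=O)(=O)C(F)(F)F)C(C)(C)C[C@H](O[Si](C)(C)C(C)(C)C)C1 | intermediate
4 | carbon monoxide | [C-]#[O+] | starting material
5 | methyl (4R)-4-(TBSO)-2,6,6-trimethylcyclohex-1-ene-1-carboxylate | CC1=C(C(=O)OC)C(C)(C)C[C@H](O[Si](C)(C)C(C)(C)C)C1 | intermediate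
6 | [(4R)-4-(TBSO)-2,6,6-trimethylcyclohex-1-en-1-yl]methanol | CC1=C(CO)C(C)(C)C[C@H](O[Si](C)(C)C(C)(C)C)C1 | intermediate
7 | [(1S,4S,6S)-4-(TBSO)-2,2,6-trimethyl-7-oxabicyclo[4.1.0]heptan-1-yl]methanol | C[C@@]12O[C@]1(CO)C(C)(C)C[C@H](O[Si](C)(C)C(C)(C)C)C2 | intermediate
8 | (1S,2R,4S)-4-(TBSO)-1-(hydroxymethyl)-2,6,6-trimethylcyclohexane-1,2-diol | OC[C@@]1(O)C(C)(C)C[C@H](O[Si](C)(C)C(C)(C)C)C[C@@]1(C)O | intermediate
9 | (1R,2R,4S)-4-(TBSO)-1,2-dihydroxy-2,6,6-trimethylcyclohexane-1-carbaldehyde | O=C[C@@]1(O)C(C)(C)C[C@H](O[Si](C)(C)C(C)(C)C)C[C@@]1(C)O | intermediate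
10 | diethyl [3-(trimethylsilyl)prop-2-yn-1-yl]phosphonate | CCOP(=O)(CC#C[Si](C)(C)C)OCC | starting material
11 | (1R,2R,4S)-4-(TBSO)-2,6,6-trimethyl-1-[(E)-4-(trimethylsilyl)but-1-en-3-yn-1-yl]cyclohexane-1,2-diol | C[Si](C)(C)C#C/C=C/[C@@]1(O)C(C)(C)C[C@H](O[Si](C)(C)C(C)(C)C)C[C@@]1(C)O | intermediate
12 | (1R,2R,4S)-1-[(E)-but-1-en-3-yn-1-yl]-4-(TBSO)-2,6,6-trimethylcyclohexane-1,2-diol | C#C/C=C/[C@@]1(O)C(C)(C)C[C@H](O[Si](C)(C)C(C)(C)C)C[C@@]1(C)O | intermediate
13 | (but-3-yn-1-yloxy)(tert-butyl)dimethylsilane | C#CCCO[Si](C)(C)C(C)(C)C | starting material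
14 | (E)-5-(TBSO)-3-methylpent-2-en-1-ol | C/C(CCO[Si](C)(C)C(C)(C)C)=C\CO | intermediate
15 | (E)-5-(TBSO)-1-(TBDPSO)-3-methylpent-2-ene | C/C(CCO[Si](C)(C)C(C)(C)C)=C\CO[Si](c1ccccc1)(c1ccccc1)C(C)(C)C | intermediate
16 | (E)-5-(TBDPSO)-3-methylpent-3-en-1-ol | C/C(CCO)=C\CO[Si](c1ccccc1)(c1ccccc1)C(C)(C)C | intermediate
17 | (E)-5-(TBDPSO)-3-methylpent-3-enoic acid | C/C(CC(=O)O)=C\CO[Si](c1ccccc1)(c1ccccc1)C(C)(C)C | intermediate
18 | (E)-5-(TBDPSO)-N-methoxy-N,3-dimethylpent-3-enamide | C/C(CC(=O)N(C)OC)=C\CO[Si](c1ccccc1)(c1ccccc1)C(C)(C)C | intermediate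
19 | (1E,7E)-9-(TBDPSO)-1-[(1R,2R,4S)-4-(TBSO)-1,2-dihydroxy-2,6,6-trimethylcyclohexyl]-7-methylnona-1,7-dien-3-yn-5-one | C/C(CC(=O)C#C/C=C/[C@@]1(O)C(C)(C)C[C@H](O[Si](C)(C)C(C)(C)C)C[C@@]1(C)O)=C\CO[Si](c2ccccc2)(c2ccccc2)C(C)(C)C | intermediate
20 | (1E,3Z,7E)-9-(TBDPSO)-3-iodo-1-[(1R,2R,4S)-4-(TBSO)-1,2-dihydroxy-2,6,6-trimethylcyclohexyl]-7-methylnona-1,3,7-trien-5-one (key-step precursor) | O=C(C/C(C)=C/CO[Si](c1ccccc1)(c1ccccc1)C(C)(C)C)/C=C(I)/C=C/[C@@]1(O)C(C)(C)C[C@H](O[Si](C)(C)C(C)(C)C)C[C@@]1(C)O | intermediate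
21 | (5Z)-5-[(2E)-4-(TBDPSO)-2-methylbut-2-en-1-ylidene]-3-{(E)-2-[(1R,2R,4S)-4-(TBSO)-1,2-dihydroxy-2,6,6-trimethylcyclohexyl]ethenyl}furan-2(5H)-one (key-step product) | CC(C)(C)[Si](c1ccccc1)(c1ccccc1)OC/C=C(C)/C=C2C=C(/C=C/[C@@]3(O)C(C)(C)C[C@H](O[Si](C)(C)C(C)(C)C)C[C@@]3(C)O)C(=O)O/2 | intermediate
22 | (5Z)-5-[(2E)-4-hydroxy-2-methylbut-2-en-1-ylidene]-3-{(E)-2-[(1R,2R,4S)-1,2,4-trihydroxy-2,6,6-trimethylcyclohexyl]ethenyl}furan-2(5H)-one | OC/C=C(C)/C=C1C=C(/C=C/[C@@]2(O)C(C)(C)C[C@H](O)C[C@@]2(C)O)C(=O)O/1 | intermediate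
23 | (2E)-3-methyl-4-[(2Z)-5-oxo-4-{(E)-2-[(1R,2R,4S)-1,2,4-trihydroxy-2,6,6-trimethylcyclohexyl]ethenyl}furan-2(5H)-ylidene]but-2-enal | O=C/C=C(C)/C=C1C=C(/C=C/[C@@]2(O)C(C)(C)C[C@H](O)C[C@@]2(C)O)C(=O)O/1 | intermediate
24 | (E)-3-methylpent-2-en-4-yn-1-ol | C#C/C(C)=C/CO | starting material
25 | (E)-5-[(4R)-4-(TBSO)-2,6,6-trimethylcyclohex-1-en-1-yl]-3-methylpent-2-en-4-yn-1-ol | CC1=C(C#C/C(C)=C/CO)C(C)(C)C[C@H](O[Si](C)(C)C(C)(C)C)C1 | intermediate
26 | (ethoxycarbonylmethylene)triphenylphosphorane | CCOC(=O)C=P(c1ccccc1)(c1ccccc1)c1ccccc1 | starting material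
27 | (E)-5-[(4R)-4-(TBSO)-2,6,6-trimethylcyclohex-1-en-1-yl]-3-methylpent-2-en-4-ynal | CC1=C(C#C/C(C)=C/C=O)C(C)(C)C[C@H](O[Si](C)(C)C(C)(C)C)C1 | intermediate
28 | ethyl (2E,4E)-7-[(4R)-4-(TBSO)-2,6,6-trimethylcyclohex-1-en-1-yl]-5-methylhepta-2,4-dien-6-ynoate | CC1=C(C#C/C(C)=C/C=C/C(=O)OCC)C(C)(C)C[C@H](O[Si](C)(C)C(C)(C)C)C1 | intermediate
29 | (2E,4E)-7-[(4R)-4-(TBSO)-2,6,6-trimethylcyclohex-1-en-1-yl]-5-methylhepta-2,4-dien-6-yn-1-ol | CC1=C(C#C/C(C)=C/C=C/CO)C(C)(C)C[C@H](O[Si](C)(C)C(C)(C)C)C1 | intermediate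
30 | 1-phenyl-1H-tetrazole-5-thiol | Sc1nnnn1-c1ccccc1 | starting material
31 | 5-{[(2E,4E)-7-[(4R)-4-(TBSO)-2,6,6-trimethylcyclohex-1-en-1-yl]-5-methylhepta-2,4-dien-6-yn-1-yl]sulfanyl}-1-phenyl-1H-tetrazole | CC1=C(C#C/C(C)=C/C=C/CSc2nnnn2-c2ccccc2)C(C)(C)C[C@H](O[Si](C)(C)C(C)(C)C)C1 | intermediate
32 | 5-{[(2E,4E)-7-[(4R)-4-(TBSO)-2,6,6-trimethylcyclohex-1-en-1-yl]-5-methylhepta-2,4-dien-6-yn-1-yl]sulfonyl}-1-phenyl-1H-tetrazole | CC1=C(C#C/C(C)=C/C=C/CS(=O)(=O)c2nnnn2-c2ccccc2)C(C)(C)C[C@H](O[Si](C)(C)C(C)(C)C)C1 | intermediate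
33 | (1R)-3,5,5-trimethyl-4-[(3E,5E)-3-methyl-7-(PT-sulfonyl)hepta-3,5-dien-1-yn-1-yl]cyclohex-3-en-1-ol | CC1=C(C#C/C(C)=C/C=C/CS(=O)(=O)c2nnnn2-c2ccccc2)C(C)(C)C[C@H](O)C1 | intermediate
34 | (5Z)-5-[(2E,4E,6E,8E)-11-[(4R)-4-hydroxy-2,6,6-trimethylcyclohex-1-en-1-yl]-2,9-dimethylundeca-2,4,6,8-tetraen-10-yn-1-ylidene]-3-{(E)-2-[(1R,2R,4S)-1,2,4-trihydroxy-2,6,6-trimethylcyclohexyl]ethenyl}furan-2(5H)-one | CC1=C(C#C/C(C)=C/C=C/C=C/C=C(C)/C=C2C=C(/C=C/[C@@]3(O)C(C)(C)C[C@H](O)C[C@@]3(C)O)C(=O)O/2)C(C)(C)C[C@H](O)C1 | target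

**Count and risks**

Total steps: 25. Longest linear sequence: 14 steps (1–8, 14–18, 25).

Steps most likely to fail:

Step 16 (carbonylative lactonisation). The acylpalladium may be captured at the enol carbon instead of oxygen, or reversible dienolisation by Et3N may scramble the E geometry of the stub alkene before ring closure. The fallback sets out from aldehyde 9 and enynol 24 and rejoins the route at 21, building the same butenolide by cross-coupling. Aldehyde 9 would be converted by Takai–Hodgson olefination (CrCl2, Bu3SnCHBr2, LiI, THF–DMF) into the ring A (E)-vinylstannane F1. Enynol 24 would be silylated (TBDPSCl, imidazole) to the silyl enyne F2. F2 would be joined to (E)-2,3-dibromopropenoic acid by Sonogashira coupling at the β-bromide with 5-exo-dig lactonisation in the same flask (PdCl2(PPh3)2, CuI, Et3N, MeCN), giving the (Z)-3-bromo-5-ylidenebutenolide F3. Stille coupling of F1 with F3 (Pd2(dba)3, AsPh3, N-methylpyrrolidone) would then give 21.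

Step 6 (epoxide hydrolysis). Ionisation at C5 may be followed by ring-contracting semipinacol shift instead of water capture, water may attack with incomplete inversion, or the silyl ether may be lost in acid. The fallback sets out from 7 and rejoins at 8. Ti(OiPr)4-mediated opening of the epoxy alcohol with benzoic acid (CH2Cl2, rt), in which the titanium alkoxide of the primary hydroxyl directs the carboxylate to the distal carbon C5 with inversion under non-protic conditions, would give the C5 benzoate F4. Any acyl migration to a neighbouring hydroxyl is harmless, because methanolysis (K2CO3, MeOH) returns triol 8.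

Step 14 (acetylide acylation). Proton transfer from the doubly activated methylene of amide 18 to the acetylide or to the lithium alkoxides may outrun addition, returning enyne and moving the β,γ-alkene into conjugation. The fallback sets out from 12 and 16 and rejoins at 19. Alcohol 16 would be oxidised (Dess–Martin periodinane, NaHCO3, CH2Cl2) to the β,γ-unsaturated aldehyde F5. The far less basic cerium acetylide of 12 (n-BuLi, then CeCl3, THF, −78 °C) would add to F5 to give the propargylic alcohol F6 as a carbinol epimer mixture, and MnO2 oxidation of that activated alcohol would give ynone 19.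

Further compounds
F1 | step 16 | (1R,2R,4S)-4-(TBSO)-2,6,6-trimethyl-1-[(E)-2-(tributylstannyl)ethenyl]cyclohexane-1,2-diol | CCCC[Sn](CCCC)(CCCC)/C=C/[C@@]1(O)C(C)(C)C[C@H](O[Si](C)(C)C(C)(C)C)C[C@@]1(C)O
F2 | step 16 | (E)-tert-butyl[(3-methylpent-2-en-4-yn-1-yl)oxy]diphenylsilane | C#C/C(C)=C/CO[Si](c1ccccc1)(c1ccccc1)C(C)(C)C
F3 | step 16 | (5Z)-3-bromo-5-[(2E)-4-(TBDPSO)-2-methylbut-2-en-1-ylidene]furan-2(5H)-one | CC(C)(C)[Si](c1ccccc1)(c1ccccc1)OC/C=C(C)/C=C2C=C(Br)C(=O)O/2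
F4 | step 6 | (1R,2S,5S)-5-(TBSO)-2-hydroxy-2-(hydroxymethyl)-1,3,3-trimethylcyclohexyl benzoate | OC[C@@]1(O)C(C)(C)C[C@H](O[Si](C)(C)C(C)(C)C)C[C@@]1(C)OC(=O)c2ccccc2
F5 | step 14 | (E)-5-(TBDPSO)-3-methylpent-3-enal | C/C(CC=O)=C\CO[Si](c1ccccc1)(c1ccccc1)C(C)(C)C
F6 | step 14 | (1E,7E)-9-(TBDPSO)-1-[(1R,2R,4S)-4-(TBSO)-1,2-dihydroxy-2,6,6-trimethylcyclohexyl]-7-methylnona-1,7-dien-3-yn-5-ol (both C5 epimers) | C/C(CC(O)C#C/C=C/[C@@]1(O)C(C)(C)C[C@H](O[Si](C)(C)C(C)(C)C)C[C@@]1(C)O)=C\CO[Si](c2ccccc2)(c2ccccc2)C(C)(C)C
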